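## Analysis of the target

The target, (7-hydroxy-2,2-dimethyl-2H-chromen-5-yl)(2-hydroxy-4,6-dimethoxyphenyl)methanone, is a benzophenone. Ring A is a 2-hydroxy-4,6-dimethoxyphenyl group. Ring B is the benzene ring of a 2,2-dimethyl-2H-chromene (O1, C2, C3, C4, C4a, C8a) with the ketone on C5 and a free hydroxyl on C7. There is no stereocentre and the molecule is achiral, so the problem is one of substitution pattern and protecting-group logic. The sensitive parts are the 2H-chromene (a styrene-like C3=C4 bond next to an allylic ether carbon, open to acid, oxidants and thermal electrocyclic ring opening), the two phenols and the tri-ortho-substituted diaryl ketone. The two methyl ethers of ring A must stay while two other phenols are set free, which rules out a late demethylation. Ring A is easy, because its oxygen pattern is that of commercial 3,5-dimethoxyphenol. The difficulty is ring B (C4a, C5, C6, C7, C8, C8a): the carbonyl sits on C5, meta to both oxygens (C7, C8a), where acylation of a resorcinol does not go, and the pyran carbon sits on C4a, where a prenyl or chromene unit has to compete with C8, the position between the two oxygens. The strategy rests on the fact that this pattern maps onto a 2-pyrone and an alkyne without any positional choice on a finished arene. C5, C6, C7 and C8, with the ketone and the C7 oxygen, are carbons C6, C5, C4 and C3 of a 6-acyl-4-alkoxy-2-pyrone. C8a and C4a, with the oxygen and the carbon chain, are the two carbons of an ynol ether.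

## Retrosynthetic reasoning

**20 to 19.** The two methoxymethyl acetals, on O7 and on the ring A oxygen, are cut last. Acetals are used because ring A already carries two methyl ethers that must remain, and dilute acid tells the two kinds of ether apart. Placing this step last keeps the free ortho-hydroxy ketone and the free C7 phenol away from oxidants and strong base.

**19 to 17 (through 18).** The O1–C2 bond is cut and the C3=C4 double bond is taken back to a benzylic methylene, which gives the ortho-prenylphenol 17. The five pyran carbons then form one prenyl group on C4a that can be brought in as an intact chain. The forward reaction is a dehydrogenation at C4 to the ortho-quinone methide 18 followed by oxa-6π closure. It needs the C8a hydroxyl to be the only free phenol.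

**17 to 16.** The C8a oxygen therefore carries a group of its own kind, the triisopropylsilyl ether of 16, which fluoride removes without touching the acetals. The silyl group is the one the ynol ether brings with it.

**16 to 14 and 5 (through 15).** This is the key disconnection. The bonds C4a–C5 and C8–C8a are cut and a one-carbon lactone bridge is added back, which leads to the 6-aroyl-4-alkoxy-2-pyrone 14 and the siloxyalkyne 5. The cut is made here because every substituent of ring B is then fixed by the two precursors: the ketone by C6 of the pyrone, the C7 oxygen by C4 of the pyrone, and the C8a oxygen and the prenyl chain by the alkyne. The forward reaction has to join the prenyl-bearing alkyne carbon to pyrone C6 and the siloxy carbon to pyrone C3, and the bridged lactone 15 has to decarboxylate.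

**14 to 13, then to 11 and 12 (12 from 7, 7 from 6).** The bond between the carbonyl carbon and C1' of ring A is cut. Ring A comes from 6 with all three oxygens in place. Its acetal in 7 is both the final protecting group and the director for the ortho-lithiation to 12. Addition of 12 to aldehyde 11 and oxidation of carbinol 13 give the ketone. This makes the route convergent and sets the ketone oxidation level before the key step.

**11 to 10, 9 and 8.** The formyl carbon of 11 is the 6-methyl carbon of commercial 8. After O-protection to 9, the vinylogously acidic methyl group is condensed to the enamine 10, whose double bond is cleaved. This two-step route is mild enough for the vinylogous acetal ester at C4.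

**5 to 4, 3, 2 and 1.** The C–O bond of the ynol ether comes from oxygenation of the acetylide 3 to the ynolate 4 and O-silylation. The bond between the propargylic CH2 and the alkyne comes from allylation of an acetylide with 1. The whole C4a side chain is thus assembled from 1 in two steps.

## Alternatives that were turned down

**Alternative 1:** Ring A is built around the carbinol carbon by a Danheiser benzannulation.
- Disconnection: C1'–C2', C2'–C3' and C5'–C6' of ring A are cut. This leads to 3-methoxycyclobut-2-en-1-one A2 and a methoxyalkyne A3 that carries the silyl-protected benzylic carbinol and the complete chromene.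
- Forward key step: heating opens A2 to a vinylketene, which adds to A3 in a [2+2] sense. The four-membered adduct opens to a dienylketene, and 6π closure with tautomerisation gives phenol A1.
- For it: the orientation of this benzannulation with ynol ethers is dependable and documented, which is more than can be said for the cycloaddition chosen here. The one free hydroxyl of ring A emerges already distinguished from the two methyl ethers.
- Against it: the key step is spent on ring A, whose pattern can be bought. A3 requires a 7-oxygenated 2,2-dimethylchromene-5-carbaldehyde, which is exactly the pattern that is hard to make. The chromene would have to survive ketene intermediates at elevated temperature (ring opening, [2+2] at C3=C4). A2 is small, volatile and sensitive. Desilylation, oxidation of the carbinol and acetal removal follow.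
- Comparison: it is stronger on precedent and on ring A selectivity. The chosen strategy instead solves ring B in its key step, takes ring A from the shelf and has the ketone at the right oxidation level before the key step.

**Alternative 2:** Ring A is made by a biomimetic Claisen cyclisation.
- Disconnection: C1'–C6' is cut. This leads to the 4-hydroxy-2-pyrone A5, whose 2-aryl-2-oxoethyl chain on C6 masks a 3,5,7-triketo ester.
- Forward key step: Mg(OMe)2 in methanol opens the lactone to the chelated triketo ester. The methylene between the two ketones attacks the ester carbonyl and gives the acylphloroglucinol A4.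
- For it: it is mild and basic, which the chromene tolerates. It uses the same cheap pyrone 8, gives the ketone directly, and this type of polyketide cyclisation is well known, so the key step is probably more reliable than the one chosen.
- Against it: the aldol mode (C2 onto the aryl ketone) competes and would give a biaryl resorcylate. A4 carries three ring A phenols, two of which must then be methylated selectively. The chromene-5-carboxylate with the difficult ring B pattern is again an input and not a result.
- Comparison: the chosen strategy offers a solution for ring B and avoids the late selective methylation, because the methyl ethers of ring A are bought.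

**Alternative 3:** Ring B is made by an Alder–Rickert sequence.
- Disconnection: C4a–C8a and C5–C6 are cut. This leads to 1,3-bis(trimethylsilyloxy)cyclohexa-1,3-diene A7 and the alkynoate A8, which carries ring A as a silyl-protected carbinol.
- Forward key step: a Diels–Alder reaction with normal electron demand gives a bicyclo[2.2.2]octadiene, which expels ethylene on heating and leaves the resorcylate A6. Its ester carbon is the future C4.
- For it: the polarisation is unambiguous (nucleophilic diene terminus onto the β-carbon of the ynoate) and the reaction class is well documented. Orientation and reactivity are therefore more secure than in the chosen step, and both oxygens and the C5 carbon land correctly.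
- Against it: the ester supplies only C4. C3, C2 and both methyl groups must be added and the pyran closed afterwards. The two ring B phenols emerge undifferentiated, the carbinol must be oxidised, and ethylene extrusion needs temperatures that endanger the benzylic silyl ether and the acetal.
- Comparison: it is stronger on the certainty of the cycloaddition. The chosen strategy delivers ring B with all five pyran carbons, the ketone and two differentiated oxygens in one step, so that three steps remain after the key step instead of at least six.

Key step: step 9

Remark: the orientation of the cycloaddition in step 9 is assumed to follow that of ynamines and ketene acetals with 2-pyrones; no result for a siloxyalkyne with a 6-acyl-2-pyrone is relied on.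

## Route

Step 1
Reactants: 1 1-bromo-3-methylbut-2-ene
Product: 2 5-methylhex-4-en-1-yne
Conditions: HC≡CMgBr (3 equiv), CuCl (cat.), THF, 0 °C to rt
Reagents that add atoms: ethynylmagnesium bromide, C#C[Mg]Br
Why: Copper-catalysed coupling of an alkynyl Grignard reagent with an allylic bromide, which should go at the primary carbon because attack at the tertiary terminus is hindered; excess acetylide suppresses double allylation, and the volatile skipped enyne is carried on as a dried, assayed solution or after fractional distillation.

Step 2
Reactants: 2 5-methylhex-4-en-1-yne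
Product: 5 triisopropyl[(5-methylhex-4-en-1-yn-1-yl)oxy]silane, via lithium 5-methylhex-4-en-1-yn-1-ide 3 (not isolated), via lithium 5-methylhex-4-en-1-yn-1-olate 4 (not isolated)
Conditions: n-BuLi, THF, −78 °C; t-BuOOLi (from t-BuOOH, LiN(SiMe3)2), −78 to 0 °C; TIPSOTf, −78 °C to rt
Reagents that add atoms: tert-butyl hydroperoxide, CC(C)(C)OO; triisopropylsilyl trifluoromethanesulfonate, CC(C)[Si](OS(=O)(=O)C(F)(F)F)(C(C)C)C(C)C
Why: Oxidation of a lithium acetylide to the ynolate by oxygen transfer from the lithium peroxide (Julia-type acetylide oxidation), followed by O-silylation with the hard, bulky silyl triflate; the low temperature should leave the doubly activated CH2 of the skipped enyne untouched, and the product is purified quickly on base-treated silica.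

Step 3
Reactants: 6 3,5-dimethoxyphenol
Product: 7 1,3-dimethoxy-5-(methoxymethoxy)benzene
Conditions: MOMCl, i-Pr2NEt, CH2Cl2, 0 °C to rt
Reagents that add atoms: chloromethyl methyl ether, COCCl
Why: O-alkylation of a phenol with an α-chloro ether (Williamson type); the acetal later directs the lithiation and is removed by dilute acid at the end.

Step 4
Reactants: 8 4-hydroxy-6-methyl-2H-pyran-2-one
Product: 9 4-(methoxymethoxy)-6-methyl-2H-pyran-2-one
Conditions: MOMCl, i-Pr2NEt, CH2Cl2, 0 °C
Reagents that add atoms: chloromethyl methyl ether, COCCl
Why: O-alkylation of the vinylogous acid at the 4-oxygen, the usual site for hard alkylating agents; the product is a vinylogous acetal ester and more acid-labile than an aryl acetal, which is why all steps up to the cycloaddition are run neutral or basic.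

Step 5
Reactants: 9 4-(methoxymethoxy)-6-methyl-2H-pyran-2-one
Product: 10 6-[(E)-2-(dimethylamino)ethenyl]-4-(methoxymethoxy)-2H-pyran-2-one
Conditions: t-BuOCH(NMe2)2, PhMe, 80 °C
Reagents that add atoms: tert-butoxybis(dimethylamino)methane, CC(C)(C)OC(N(C)C)N(C)C
Why: The 6-methyl group is acidified through C5=C6 and C3=C4 by the lactone carbonyl and should condense with the aminal ester to the push-pull enamine (the first stage of a Leimgruber–Batcho sequence); the usual SeO2 oxidation of 6-methyl-2-pyrones at 150–160 °C is avoided because the water and H2SeO3 it forms would cleave the vinylogous acetal ester.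

Step 6
Reactants: 10 6-[(E)-2-(dimethylamino)ethenyl]-4-(methoxymethoxy)-2H-pyran-2-one
Product: 11 4-(methoxymethoxy)-2-oxo-2H-pyran-6-carbaldehyde
Conditions: NaIO4, THF/H2O, rt
Reagents that add atoms: sodium periodate, [Na+].[O-]I(=O)(=O)=O
Why: Oxidative cleavage of the electron-rich enamine double bond by periodate, the known second stage of the methyl-to-formyl conversion of activated methyl groups; the electron-poor ring double bonds and the acetal should not react.

Step 7
Reactants: 7 1,3-dimethoxy-5-(methoxymethoxy)benzene; 11 4-(methoxymethoxy)-2-oxo-2H-pyran-6-carbaldehyde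
Product: 13 racemic 6-{[2,4-dimethoxy-6-(methoxymethoxy)phenyl](hydroxy)methyl}-4-(methoxymethoxy)-2H-pyran-2-one, via [2,4-dimethoxy-6-(methoxymethoxy)phenyl]lithium 12 (not isolated)
Conditions: 7, n-BuLi, THF, 0 °C; then added to 11, THF, −78 °C; aq NH4Cl
Reagents that add atoms: none
Why: Directed ortho-metalation between the acetal and a methoxy group (the acetal is the stronger director and two such sites stand against one between the methoxy groups), then 1,2-addition to the aldehyde, which at −78 °C with inverse addition should be much faster than attack on the lactone; the new carbinol centre forms as a racemate and is removed in step 8.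

Step 8
Reactants: 13 racemic 6-{[2,4-dimethoxy-6-(methoxymethoxy)phenyl](hydroxy)methyl}-4-(methoxymethoxy)-2H-pyran-2-one
Product: 14 6-[2,4-dimethoxy-6-(methoxymethoxy)benzoyl]-4-(methoxymethoxy)-2H-pyran-2-one
Conditions: Dess–Martin periodinane, pyridine, CH2Cl2, 0 °C to rt
Reagents that add atoms: none
Why: Dess–Martin oxidation of a doubly activated secondary alcohol under neutral conditions; pyridine buffers the acetic acid so that the vinylogous acetal ester survives.

Step 9
Reactants: 14 6-[2,4-dimethoxy-6-(methoxymethoxy)benzoyl]-4-(methoxymethoxy)-2H-pyran-2-one; 5 triisopropyl[(5-methylhex-4-en-1-yn-1-yl)oxy]silane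
Product: 16 [2,4-dimethoxy-6-(methoxymethoxy)phenyl]{5-(methoxymethoxy)-2-(3-methylbut-2-en-1-yl)-3-[(triisopropylsilyl)oxy]phenyl}methanone, via bridged lactone cycloadduct 15 (not isolated)
Conditions: 5 (2 equiv), PhMe, 110–130 °C, sealed tube
Reagents that add atoms: none
Why: The pyrone 14 serves as the 4π component (C3=C4–C5=C6) and the ynol ether 5 as the 2π component in a thermal Diels–Alder reaction with inverse electron demand, the HOMO of 5 (largest coefficient on the prenyl-bearing carbon) meeting the LUMO of 14, which the lactone and aroyl carbonyls lower. The prenyl-bearing carbon should bond to pyrone C6 and the siloxy carbon to pyrone C3 (target bonds C4a–C5 and C8–C8a), which closes the six-membered carbocycle in a concerted, asynchronous, suprafacial [4+2] mode and gives the 2-oxabicyclo[2.2.2]octadienone 15. 15 should lose CO2 at once by retro-[4+2] cycloreversion, which is irreversible and aromatises ring B to 16. The closest known reaction type is the Diels–Alder/decarboxylation of 2-pyrones with ynamines and ketene acetals, which gives anilines and aryl ethers with this orientation; siloxyalkynes are established 2π partners in benzannulations with vinylketenes, but their pairing with a 6-acyl-2-pyrone is not documented. Regioselectivity is the selectivity needed: C6 is the electrophilic diene terminus (δ-carbon of the dienyl lactone, bearing the ring oxygen) and C3 the nucleophilic one (β-carbon of the C4 enol ether), which matches the polarisation of 5. The aroyl group mainly lowers the LUMO; its own conjugative pull would favour attack at C3, so it opposes the orientation and is expected to be outweighed by the three effects named, not to be the source of control. Chemoselectivity follows from the absence of any Lewis acid (no [2+2] with the ketone or enone) and from the inertness of the trisubstituted prenyl alkene as a dienophile. No stereocentre results, since the two bridgehead centres of racemic 15 vanish on aromatisation.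

Step 10
Reactants: 16 [2,4-dimethoxy-6-(methoxymethoxy)phenyl]{5-(methoxymethoxy)-2-(3-methylbut-2-en-1-yl)-3-[(triisopropylsilyl)oxy]phenyl}methanone
Product: 17 [2,4-dimethoxy-6-(methoxymethoxy)phenyl][3-hydroxy-5-(methoxymethoxy)-2-(3-methylbut-2-en-1-yl)phenyl]methanone
Conditions: TBAF, THF, 0 °C; aq NH4Cl
Reagents that add atoms: none
Why: Fluoride-induced cleavage of an aryl silyl ether, driven by the Si–F bond and the phenoxide leaving group; acetals, ketone and prenyl group should be unaffected.

Step 11
Reactants: 17 [2,4-dimethoxy-6-(methoxymethoxy)phenyl][3-hydroxy-5-(methoxymethoxy)-2-(3-methylbut-2-en-1-yl)phenyl]methanone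
Product: 19 [2,4-dimethoxy-6-(methoxymethoxy)phenyl][7-(methoxymethoxy)-2,2-dimethyl-2H-chromen-5-yl]methanone, via ortho-quinone methide 18 (not isolated)
Conditions: DDQ, PhH, 80 °C
Reagents that add atoms: none
Why: DDQ abstracts hydride from the benzylic and allylic CH2 of the ortho-prenylphenol to give the ortho-quinone methide 18, which closes by oxa-6π electrocyclisation (the known oxidative cyclisation of ortho-prenylphenols to 2,2-dimethylchromenes); the C8a hydroxyl is the only free phenol, so only one mode of closure exists.

Step 12
Reactants: 19 [2,4-dimethoxy-6-(methoxymethoxy)phenyl][7-(methoxymethoxy)-2,2-dimethyl-2H-chromen-5-yl]methanone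
Product: 20 (7-hydroxy-2,2-dimethyl-2H-chromen-5-yl)(2-hydroxy-4,6-dimethoxyphenyl)methanone
Conditions: 3 M aq HCl, MeOH, 45 °C
Reagents that add atoms: none
Why: Acid-catalysed cleavage of the two aryl methoxymethyl acetals by transacetalisation to methanol; the methyl ethers are inert, and the chromene should tolerate dilute methanolic acid at moderate temperature.

## Compound list

1 | 1-bromo-3-methylbut-2-ene | CC(C)=CCBr | starting material
2 | 5-methylhex-4-en-1-yne | C#CCC=C(C)C | intermediate
3 | lithium 5-methylhex-4-en-1-yn-1-ide | [Li+].[C-]#CCC=C(C)C | intermediate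
4 | lithium 5-methylhex-4-en-1-yn-1-olate | [Li+].[O-]C#CCC=C(C)C | intermediate
5 | triisopropyl[(5-methylhex-4-en-1-yn-1-yl)oxy]silane | CC(C)=CCC#CO[Si](C(C)C)(C(C)C)C(C)C | intermediate
6 | 3,5-dimethoxyphenol | COc1cc(O)cc(OC)c1 | starting material
7 | 1,3-dimethoxy-5-(methoxymethoxy)benzene | COCOc1cc(OC)cc(OC)c1 | intermediate
8 | 4-hydroxy-6-methyl-2H-pyran-2-one | CC1=CC(O)=CC(=O)O1 | starting material
9 | 4-(methoxymethoxy)-6-methyl-2H-pyran-2-one | CC1=CC(OCOC)=CC(=O)O1 | intermediate
10 | 6-[(E)-2-(dimethylamino)ethenyl]-4-(methoxymethoxy)-2H-pyran-2-one | CN(C)/C=C/C1=CC(OCOC)=CC(=O)O1 | intermediate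
11 | 4-(methoxymethoxy)-2-oxo-2H-pyran-6-carbaldehyde | O=CC1=CC(OCOC)=CC(=O)O1 | intermediate
12 | [2,4-dimethoxy-6-(methoxymethoxy)phenyl]lithium | [Li]c1c(OC)cc(OC)cc1OCOC | intermediate
13 | racemic 6-{[2,4-dimethoxy-6-(methoxymethoxy)phenyl](hydroxy)methyl}-4-(methoxymethoxy)-2H-pyran-2-one | COCOc1cc(OC)cc(OC)c1C(O)C1=CC(OCOC)=CC(=O)O1 | intermediate
14 | 6-[2,4-dimethoxy-6-(methoxymethoxy)benzoyl]-4-(methoxymethoxy)-2H-pyran-2-one | COCOc1cc(OC)cc(OC)c1C(=O)C1=CC(OCOC)=CC(=O)O1 | intermediate
15 | racemic 1-[2,4-dimethoxy-6-(methoxymethoxy)benzoyl]-5-(methoxymethoxy)-7-(3-methylbut-2-en-1-yl)-8-[(triisopropylsilyl)oxy]-2-oxabicyclo[2.2.2]octa-5,7-dien-3-one | COCOC1=CC2(C(=O)c3c(OCOC)cc(OC)cc3OC)OC(=O)C1C(O[Si](C(C)C)(C(C)C)C(C)C)=C2CC=C(C)C | intermediate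
16 | [2,4-dimethoxy-6-(methoxymethoxy)phenyl]{5-(methoxymethoxy)-2-(3-methylbut-2-en-1-yl)-3-[(triisopropylsilyl)oxy]phenyl}methanone | COCOc1cc(OC)cc(OC)c1C(=O)c1cc(OCOC)cc(O[Si](C(C)C)(C(C)C)C(C)C)c1CC=C(C)C | intermediate
17 | [2,4-dimethoxy-6-(methoxymethoxy)phenyl][3-hydroxy-5-(methoxymethoxy)-2-(3-methylbut-2-en-1-yl)phenyl]methanone | COCOc1cc(OC)cc(OC)c1C(=O)c1cc(OCOC)cc(O)c1CC=C(C)C | intermediate
18 | (6Z)-5-[2,4-dimethoxy-6-(methoxymethoxy)benzoyl]-3-(methoxymethoxy)-6-(3-methylbut-2-en-1-ylidene)cyclohexa-2,4-dien-1-one | O=C1C=C(OCOC)C=C(C(=O)c2c(OCOC)cc(OC)cc2OC)/C1=C/C=C(C)C | intermediate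
19 | [2,4-dimethoxy-6-(methoxymethoxy)phenyl][7-(methoxymethoxy)-2,2-dimethyl-2H-chromen-5-yl]methanone | COCOc1cc(OC)cc(OC)c1C(=O)c1cc(OCOC)cc2OC(C)(C)C=Cc12 | intermediate
20 | (7-hydroxy-2,2-dimethyl-2H-chromen-5-yl)(2-hydroxy-4,6-dimethoxyphenyl)methanone | COc1cc(O)c(C(=O)c2cc(O)cc3c2C=CC(C)(C)O3)c(OC)c1 | target

## Step count and least certain steps

Total step count: 12. Longest linear sequence: 9 steps (steps 4 to 12, from 8).

**Step 9 (key step).** Two things are most likely to go wrong.
- The cycloaddition may be too slow, because the 4-alkoxy donor raises the LUMO of the pyrone. Thermal decay of 5 (silyl migration to a silylketene, protonolysis by traces of acid) could then outrun it.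
- The orientation may be eroded, because the aroyl group by itself would direct the nucleophilic alkyne carbon to C3.

The fallback gives up the cycloaddition and builds ring B by classical substitution of a 3,5-dihydroxybenzoate. It sets out from 12 (made from 7 as in step 7) and comes back to the route at 19. Commercial methyl 3,5-dihydroxybenzoate F1 is protected with MOMCl and i-Pr2NEt to methyl 3,5-bis(methoxymethoxy)benzoate F2. Bromination with NBS in MeCN, which for 3,5-dialkoxybenzoates goes ortho to the ester and para to an oxygen, should give methyl 2-bromo-3,5-bis(methoxymethoxy)benzoate F3. Stille coupling with tributyl(3-methylbut-2-en-1-yl)stannane under Pd(PPh3)4 (zerovalent palladium) in DMF should give methyl 3,5-bis(methoxymethoxy)-2-(3-methylbut-2-en-1-yl)benzoate F4. Dilute HCl in methanol frees methyl 3,5-dihydroxy-2-(3-methylbut-2-en-1-yl)benzoate F5. DDQ should close the only ortho hydroxyl to methyl 7-hydroxy-2,2-dimethyl-2H-chromene-5-carboxylate F6, and MOMCl gives methyl 7-(methoxymethoxy)-2,2-dimethyl-2H-chromene-5-carboxylate F7. Addition of 12 to this ester at −78 to 0 °C should stop at ketone 19, because a tri-ortho-substituted benzophenone resists a second addition of the hindered aryllithium.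

**Step 5 (with step 6).** The vinylogous acetal at C4 may be exchanged or lost through dimethylamine or alkoxide released during the enamination, or the condensation at the weakly acidic methyl group may stay incomplete. The fallback sets out from 9 and comes back at 11. Radical bromination (NBS, AIBN, PhCF3, 80 °C, solid K2CO3) should give 6-(bromomethyl)-4-(methoxymethoxy)-2H-pyran-2-one F8, which trimethylamine N-oxide in MeCN converts to the aldehyde 11 by a Kornblum-type oxidation.

**Step 7.** The aryl anion may attack the lactone carbonyl or C6 of the pyrone, and partial metalation between the two methoxy groups would give an isomeric adduct. The fallback sets out from 7 and comes back at 13. The lithiated arene is quenched with iodine to 2-iodo-1,5-dimethoxy-3-(methoxymethoxy)benzene F9, which can be freed from its isomer at this stage. Iodine–magnesium exchange with i-PrMgCl·LiCl at −20 °C gives [2,4-dimethoxy-6-(methoxymethoxy)phenyl]magnesium chloride F10, a milder nucleophile of a kind known to tolerate esters, which is added to 11 at −78 °C to give 13.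

**Step 2.** Base may isomerise the skipped enyne at its propargylic and allylic CH2 during acetylide formation, oxygen transfer may stay incomplete, and the siloxyalkyne may be lost by protonolysis on silica. The fallback is a Kowalski ester homologation. It does not draw on a numbered compound: commercial methyl 4-methylpent-3-enoate F11 takes the place of 1 and 2, and the route is rejoined at ynolate 4. F11 is added to LiCHBr2 (from CH2Br2 and lithium 2,2,6,6-tetramethylpiperidide, THF, −78 °C), and LiN(SiMe3)2 should convert the adduct to lithium 1,1-dibromo-5-methylhexa-1,4-dien-2-olate F12. n-BuLi then triggers bromine–lithium exchange and 1,2-shift to 4, which is silylated to 5 as in step 2.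

**Step 11.** Hydride abstraction may be slow on a ring deactivated by the aroyl group, so that oxidation of the electron-rich ring A or over-oxidation competes. The fallback sets out from 17 and comes back at 19. PhSeCl with pyridine in CH2Cl2 at −78 °C should effect selenoetherification, the phenol attacking the tertiary carbon of the seleniranium ion, to give racemic [2,4-dimethoxy-6-(methoxymethoxy)phenyl][7-(methoxymethoxy)-2,2-dimethyl-3-(phenylselanyl)-3,4-dihydro-2H-chromen-5-yl]methanone F13. Oxidation with H2O2 and syn-elimination of the selenoxide, which can only go toward C4, gives 19.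

## Further compounds

F1 | step 9 | methyl 3,5-dihydroxybenzoate | COC(=O)c1cc(O)cc(O)c1
F2 | step 9 | methyl 3,5-bis(methoxymethoxy)benzoate | COCOc1cc(OCOC)cc(C(=O)OC)c1
F3 | step 9 | methyl 2-bromo-3,5-bis(methoxymethoxy)benzoate | COCOc1cc(OCOC)c(Br)c(C(=O)OC)c1
F4 | step 9 | methyl 3,5-bis(methoxymethoxy)-2-(3-methylbut-2-en-1-yl)benzoate | COCOc1cc(OCOC)c(CC=C(C)C)c(C(=O)OC)c1
F5 | step 9 | methyl 3,5-dihydroxy-2-(3-methylbut-2-en-1-yl)benzoate | COC(=O)c1cc(O)cc(O)c1CC=C(C)C
F6 | step 9 | methyl 7-hydroxy-2,2-dimethyl-2H-chromene-5-carboxylate | COC(=O)c1cc(O)cc2OC(C)(C)C=Cc12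
F7 | step 9 | methyl 7-(methoxymethoxy)-2,2-dimethyl-2H-chromene-5-carboxylate | COCOc1cc(C(=O)OC)c2C=CC(C)(C)Oc2c1
F8 | step 5 | 6-(bromomethyl)-4-(methoxymethoxy)-2H-pyran-2-one | BrCC1=CC(OCOC)=CC(=O)O1
F9 | step 7 | 2-iodo-1,5-dimethoxy-3-(methoxymethoxy)benzene | COCOc1cc(OC)cc(OC)c1I
F10 | step 7 | [2,4-dimethoxy-6-(methoxymethoxy)phenyl]magnesium chloride | COCOc1cc(OC)cc(OC)c1[Mg]Cl
F11 | step 2 | methyl 4-methylpent-3-enoate | COC(=O)CC=C(C)C
F12 | step 2 | lithium 1,1-dibromo-5-methylhexa-1,4-dien-2-olate | [Li+].[O-]C(CC=C(C)C)=C(Br)Br
F13 | step 11 | racemic [2,4-dimethoxy-6-(methoxymethoxy)phenyl][7-(methoxymethoxy)-2,2-dimethyl-3-(phenylselanyl)-3,4-dihydro-2H-chromen-5-yl]methanone | COCOc1cc(OC)cc(OC)c1C(=O)c1cc(OCOC)cc2OC(C)(C)C([Se]c3ccccc3)Cc12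
A1 | alternative 1 | racemic 2-{[(tert-butyldimethylsilyl)oxy][7-(methoxymethoxy)-2,2-dimethyl-2H-chromen-5-yl]methyl}-3,5-dimethoxyphenol | COc1cc(O)c(C(O[Si](C)(C)C(C)(C)C)c2cc(OCOC)cc3OC(C)(C)C=Cc23)c(OC)c1
A2 | alternative 1 | 3-methoxycyclobut-2-en-1-one | COC1=CC(=O)C1
A3 | alternative 1 | racemic tert-butyl({3-methoxy-1-[7-(methoxymethoxy)-2,2-dimethyl-2H-chromen-5-yl]prop-2-yn-1-yl}oxy)dimethylsilane | COC#CC(O[Si](C)(C)C(C)(C)C)c1cc(OCOC)cc2OC(C)(C)C=Cc12
A4 | alternative 2 | [7-(methoxymethoxy)-2,2-dimethyl-2H-chromen-5-yl](2,4,6-trihydroxyphenyl)methanone | O=C(c1c(O)cc(O)cc1O)c1cc(OCOC)cc2OC(C)(C)C=Cc12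
A5 | alternative 2 | 4-hydroxy-6-{2-[7-(methoxymethoxy)-2,2-dimethyl-2H-chromen-5-yl]-2-oxoethyl}-2H-pyran-2-one | O=C(CC1=CC(O)=CC(=O)O1)c1cc(OCOC)cc2OC(C)(C)C=Cc12
A6 | alternative 3 | racemic methyl 2-{[(tert-butyldimethylsilyl)oxy][2,4-dimethoxy-6-(methoxymethoxy)phenyl]methyl}-4,6-dihydroxybenzoate | COC(=O)c1c(O)cc(O)cc1C(O[Si](C)(C)C(C)(C)C)c1c(OCOC)cc(OC)cc1OC
A7 | alternative 3 | 1,3-bis(trimethylsilyloxy)cyclohexa-1,3-diene | C[Si](C)(C)OC1=CC(O[Si](C)(C)C)=CCC1
A8 | alternative 3 | racemic methyl 4-[(tert-butyldimethylsilyl)oxy]-4-[2,4-dimethoxy-6-(methoxymethoxy)phenyl]but-2-ynoate | COC(=O)C#CC(O[Si](C)(C)C(C)(C)C)c1c(OCOC)cc(OC)cc1OC
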